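Begin with the easy step and count ligands. Each exchange uses one incoming ligand and releases one leaving ligand, and in the flask double exchange of the whole starting complex would take 1.54 of the incoming charge, so the incoming ligand is the limiting reagent.

| setting | cedar | birch | alder | flask |
|---|---|---|---|---|
| starting complex | 0.021 M | 0.021 M | 0.021 M | 0.021 M |
| incoming ligand | 0.0273 M | 0.0273 M | 0.014 M | 0.0273 M |
| scavenger | 4.2 mM (fed, over 4.0 min) | 9.4 mM (fed, over 4.0 min) | 6.3 mM (fed, over 4.0 min) | 6.30 mM (fed, over 4.0 min) |
| remark | run made earlier | run made earlier | run made earlier |  |
| time |  |  |  | 20 min |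

| run | time / min | starting complex / % | complex with two exchanged / % |
|---|---|---|---|
| cedar | 1.50 | 89.6 | 3.2 |
| cedar | 2.50 | 85.0 | 6.9 |
| cedar | 4.00 | 79.8 | 11.3 |
| cedar | 6.00 | 74.2 | 16.2 |
| cedar | 8.00 | 70.2 | 19.3 |
| cedar | 12.0 | 66.5 | 24.6 |
| cedar | 20.0 | 60.5 | 29.4 |
| birch | 3.00 | 82.5 | 8.3 |
| birch | 6.00 | 73.4 | 15.9 |
| birch | 8.00 | 69.8 | 19.6 |
| birch | 12.0 | 64.4 | 25.6 |
| birch | 15.0 | 62.4 | 28.5 |
| birch | 20.0 | 59.6 | 32.4 |
| alder | 4.00 | 87.9 | 4.0 |
| alder | 8.00 | 82.5 | 7.6 |
| alder | 12.0 | 79.2 | 11.8 |
| alder | 15.0 | 78.7 | 12.9 |
| alder | 20.0 | 75.0 | 15.4 |

(each reading ± 0.5 percentage points)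

- leaving ligand is meant together with its idle adduct
- steps under discussion: complex with one exchanged + incoming ligand <-> leaving ligand + complex with two exchanged; leaving ligand + incoming ligand <-> idle adduct; leaving ligand + complex with two exchanged -> side product; starting complex + incoming ligand <-> leaving ligand + complex with one exchanged; scavenger + leaving ligand -> scavenged by-product
- the earlier runs do not show how much of incoming ligand is bound; that part of a forecast is a guess

- part of the starting complex that has reacted at 20 min
- share of the unused incoming ligand that is free and not bound as idle adduct, at 20 min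

Turn the scavenger first. By hand, more of it removes more leaving ligand and should raise conversion, yet from cedar to birch conversion at 20 min moves by 0.9 percentage points, with a reading scatter of 0.5 points. Turn the incoming ligand next. By hand, less of it slows both exchanges, and alder, whose scavenger charge lies between cedar's and birch's, reaches 25.0%, less than cedar's 39.5%. No run turns the starting complex; by hand, it sets how much leaving ligand a given conversion releases. So take the mean of cedar and birch for the flask, 39.9% conversion.

By the same mean of cedar and birch, the exchanges in the flask use about 0.545 of the incoming charge, leaving about 0.455 unused, and the scavenger charge equals 0.231 of the incoming charge. Define the load as the released leaving ligand not taken by scavenger over the unused incoming ligand: 0.691 if the whole scavenger charge has reacted. If binding is tight, a load below one leaves about one minus the load of the unused incoming ligand free, and a load of one is the crossing, where leaving ligand stops being the smaller partner. My guess, since the runs do not show binding, is 30.9%.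

The forecast gives 40% and 50%, holding that “the weak scavenger effect argues against very tight binding”. Its free share is higher than mine.

The flask gives 39.8% reacted and a free share of 24.8%.

    complex with one exchanged + incoming ligand ⇌ leaving ligand + complex with two exchanged (K = 18.0, k = 22.0 M⁻¹ min⁻¹)
    leaving ligand + incoming ligand ⇌ idle adduct, settled at all times (K = 4900 M⁻¹)
    leaving ligand + complex with two exchanged → side product (k = 3.70 M⁻¹ min⁻¹)
    starting complex + incoming ligand ⇌ leaving ligand + complex with one exchanged (K = 0.250, k = 2.90 M⁻¹ min⁻¹)
    scavenger + leaving ligand → scavenged by-product (k = 250 M⁻¹ min⁻¹)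

In the flask, half the first exchange's turnover up to 20 min is done by 3.71 min and half the scavenger's later, by 11.8 min, and 22% of the scavenger charge remains at 20.0 min. Counting that remainder raises the load from 0.691 to 0.802, which gives a free share of 19.8%, lower than the flask's 24.8%; at 20.0 min the flask holds 6.18 × 10⁻⁴ M leaving ligand beside 0.00929 M idle adduct. In the neighbour flask with 0.0053 M starting complex, its simulated conversion, complex with two exchanged and scavenged by-product give a load of 0.277, so a free share of 72.3%. Its computed free share is 72.7%.

The data were computed from invented constants, noise included.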